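## The problem

Compound 22 is a cyclobutane whose two adjacent quaternary carbons, C5 and C6 of a 1,7-dioxadispiro[4.0.4.2]dodecane, are each the C5 of a 4-bromo-3-(1-acetoxybutyl)furan-2(5H)-one (rings A and B). The other two ring carbons, C11 and C12, are CHBr groups. There are six stereocentres. On the four-membered ring the two lactone oxygens are trans, the two bromines are trans, and each bromine is trans to the lactone oxygen on the neighbouring spiro carbon, so the core has a twofold axis and its four centres can be set relative to one another. The two acetoxy-bearing carbons lie three bonds from the nearest spiro carbon and carry opposite descriptors (one R, one S). The core cannot be expected to control them, but because of the axis the unlike pair is one compound whichever half is R. Sensitive points are the vinylogous acyl bromides (C4–Br, C10–Br), the vicinal dibromide, the acetates, and the strained ring itself: with oxygen and acyl carbon on adjacent carbons it can cleave by retro-aldol as an alkoxide and, while it is a cyclobutene, by conrotatory opening. The feature that allows the key step is the C5–C6 bond. It joins two carbons that each carry one oxygen and one carboxyl-level carbon with the oxygens trans, which is the relationship of C6 and C3 in a 3-oxy-2-pyrone-6-carboxylate, whose C5 and C4 become C12 and C11.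

## Retrosynthesis

**Acetates, one with inversion (22 ⇒ 21 ⇒ 20).** The last bonds made are the two ester C–O bonds. Because of the twofold axis it is enough to reach the like diol 20, acetylate one of its two homotopic hydroxyls (21) and esterify the other with inversion. Building the two butenolides one after the other with opposite reagents would double the ring-building steps and expose a finished bromobutenolide to the base of the second ring closure. The price is a statistical monoacylation; the final step must be a clean SN2 displacement at a carbinol flanked by the butenolide.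

**Carbinol C–H bonds and the resolution (20 ⇒ 18).** Two C–H bonds are cut back to diketone 18, an alkenyl n-propyl ketone on each half and a good case for reagent control. The reduction has a second use. Nothing earlier can fix the absolute sense of the core, and a reagent that gives the same carbinol configuration on either enantiomer of racemic 18 turns the enantiomers into diastereomers, so separation at 20 is the resolution and costs no step. An earlier resolution would save material but adds a step or a hindered ester, and is kept as a fallback. The separation must be made at 20 or 21, because after the inversion the product from the wrong core would be the enantiomer of 22.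

**Vinylic bromides (18 ⇒ 16).** The two vinylic C–Br bonds are traced to the enol C–O bonds of bis(tetronic acid) 16. This keeps the nucleophile-sensitive bromides out of all earlier steps and leaves both rings closable by enolate chemistry. The forward reaction must activate the ring enol oxygen and not the oxygen of the 3-acyl group.

**Butenolide rings (16 ⇒ 14 ⇒ 8 + 12; 12 ⇐ 11 ⇐ 9 + 10).** Cutting C3–C4 and C9–C10 (Lacey–Dieckmann) and then the two acyl–oxygen bonds gives diol diester 8 and two molecules of butanoylketene 12, each released from one molecule of acyl Meldrum's acid 11 (from 9 and 10). This uses the esters and tertiary hydroxyls that the ring synthesis delivers anyway, and an acylketene reaches a hindered tertiary alcohol without base. 8 has only the four ring stereocentres and a twofold axis. The forward steps must never form an alkoxide of 8 and must close two rings without touching the dibromide.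

**Lactone and silyl ether (8 ⇒ 6).** 8 is the methanolysis product of β-lactone 6 after loss of the silyl group; one ester C–O bond and the Si–O bond are cut. The lactone exists only to hold the oxygens of the two quaternary centres trans, and is then opened at the acyl carbon. Acid is preferred for both operations because it never gives the tertiary alkoxide.

**Ring bromines (6 ⇒ 5).** The two ring C–Br bonds are cut here and not at the end. Keeping the cyclobutene to the bis-spiro stage looks shorter but has two faults:
- A monocyclic cyclobutene with trans oxygen substituents on its sp3 carbons is set up for conrotatory opening with both donors turning outward, and it would have to survive the 85 °C acylation and the Dieckmann base.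
- In the bis-spiro diene the rear-side path to the required dibromide runs past a vinylic bromine held close to the ring face, so bromide should enter next to the ring oxygens and give the other trans-dibromide.

In 5 the ring cannot open, the only alkene is the one to be brominated, and the bulky silyloxy group on C4 should send the C5 bromine anti to itself, which is what 22 needs.

**The four-membered ring (5 ⇒ 4).** The C1–C4 bond of 5 is cut, giving pyrone 4. No ground-state alternative joins two such carbons with the oxygens forced trans; here the bridge does it. The precursor is flat and achiral. The forward step must favour 4π closure over ketene formation and dimerisation, and leaves the alkene for step 5.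

**Pyrone (4 ⇒ 3 ⇒ 2 ⇒ 1).** The Si–O and ester C–O bonds are cut back to salt 2, the known dehydration product of galactaric acid 1, which supplies all six carbons with the oxygens in place.

## Roads not taken

**Alternative 1: oxaspiropentane ring expansion.** The cut runs from one spiro carbon to a ring CH2 and leaves the second spiro carbon as a ketone. Forward, cyclopropylidene butenolide A1 would be epoxidised to oxaspiropentane A2, and LiI or BF3·OEt2 would open the epoxide at C5 with migration of a cyclopropane bond to give spiro cyclobutanone A3.
- Merits: ground-state chemistry; the bromobutenolide and its carbinol are made on an ordinary butenolide; and the two halves arrive one after the other, so the unlike side chains need no statistical step. In that respect it is better than the chosen plan.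
- Weak points: A3 has two methylenes where 22 has CHBr–CHBr, so both must be oxidised and then brominated with control. The second butenolide must still be built on the ketone with the oxygens trans. The cation needed at C5 is allylic to an electron-poor bromo-enoate. Iodide can exchange the vinylic bromine.
- Comparison: the chosen plan sets against the better handling of the side chains a single step that delivers all four ring carbons at the right oxidation level, with the trans oxygens fixed by a bridge.

**Alternative 2: tartrate-derived cyclobutene, double Dieckmann.** The cuts are the same C3–C4 bonds as in the chosen route, made on a cyclobutene. Dimethyl (2R,3R)-tartrate A4 would have to be turned into cyclobutene diol diester A5, acylated to bis(3-oxohexanoate) A6 and closed with base to A7.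
- Merits: both quaternary centres come from the chiral pool with the right absolute sense (retention at both carbons), so no resolution and no photochemistry. This is a real advantage over the chosen plan.
- Weak points: attaching a cis-vinylene unit to both α-carbons of a tartrate while the diol stays trans has no direct precedent, and a trans-fused acetal cannot hold the diol on a four-membered ring. A5 and A6 are the monocyclic donor-substituted cyclobutenes whose ring opening and retro-aldol cleavage the chosen route avoids. A7 still needs bromine added last, across faces guarded by the C4 substituents.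
- Comparison: the endgame is shared. The chosen plan pays with a resolution and sets against it a ring-forming step of known type and a locked, then saturated, ring through all thermal and basic steps.

**Alternative 3: cyclobutenedione doubly annulated.** Both C4–C5 bonds and both lactone C–O bonds are cut. Cyclobut-3-ene-1,2-dione A8 would take up two equivalents of the lithium carbenoid made from gem-dibromoacrylate A9 at −100 °C, and the alkoxides would close onto the esters to give A10.
- Merits: the shortest route on paper, highly convergent, with the side-chain carbinols from a building block. The vinylic bromine is present from the start, so the enol-activation question of step 10 never arises; there it is better.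
- Weak points: after both additions two alkoxide oxygens sit trans on the sp3 carbons of a cyclobutene, the best case for anion-accelerated conrotatory opening, which competes with lactonisation. Nothing controls the trans course of the second addition. The bromine–lithium exchange must pick the bromine cis to the ester, and the α-bromoalkenyllithium can rearrange or attack its own ester. A10 carries like (S,S) side chains, so one centre must still be inverted, now after statistical removal of one of two homotopic silyl ethers. The final bromine addition meets the same facial problem.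
- Comparison: several steps shorter if everything worked. The chosen plan is longer, but each step is of a known type and the ring is never an alkoxide-bearing cyclobutene.

Key step: step 4

Remarks on the chemistry:
- 4 is achiral and no chiral reagent acts before step 11, so 5 to 18 are racemates; names and SMILES show the enantiomer that is carried into 20.
- Where one reagent acts on both equivalent halves in one operation, the half-reacted compound is listed as an intermediate that is not isolated.

Step 1
Reactants: 1 galactaric acid
Product: 2 sodium 3-acetoxy-2-oxo-2H-pyran-6-carboxylate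
Conditions: Ac2O, NaOAc, 100 °C
Reagents that add atoms: acetic anhydride CC(=O)OC(C)=O; sodium acetate CC(=O)[O-].[Na+]
Why: Known dehydrative cyclisation of galactaric acid: peracetylation, two β-eliminations of acetic acid and lactonisation give the 3-acetoxy-2-pyrone-6-carboxylate, collected as its sodium salt.

Step 2
Reactants: 2 sodium 3-acetoxy-2-oxo-2H-pyran-6-carboxylate
Product: 3 methyl 3-hydroxy-2-oxo-2H-pyran-6-carboxylate
Conditions: H2SO4, MeOH, reflux
Reagents that add atoms: methanol CO
Why: Fischer esterification with concurrent acid-catalysed methanolysis of the enol acetate; the 2-pyrone ring is stable to anhydrous acid.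

Step 3
Reactants: 3 methyl 3-hydroxy-2-oxo-2H-pyran-6-carboxylate
Product: 4 methyl 3-[(tert-butyldimethylsilyl)oxy]-2-oxo-2H-pyran-6-carboxylate
Conditions: TBSCl, imidazole, DMF, 0 °C to rt
Reagents that add atoms: tert-butyldimethylsilyl chloride CC(C)(C)[Si](C)(C)Cl
Why: Imidazole-mediated silylation of an acidic enolic hydroxyl; TBS is chosen because its bulk is meant to steer the bromine addition in step 5.

Step 4
Reactants: 4 methyl 3-[(tert-butyldimethylsilyl)oxy]-2-oxo-2H-pyran-6-carboxylate
Product: 5 methyl (1R,4R)-4-[(tert-butyldimethylsilyl)oxy]-3-oxo-2-oxabicyclo[2.2.0]hex-5-ene-1-carboxylate (racemate)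
Conditions: hν (300 nm, Pyrex), degassed CH2Cl2 (0.01 M), −20 °C, flow reactor; solution kept cold for step 5
Reagents that add atoms: none
Why: Excitation of the 2-pyrone (π,π* singlet) is followed by disrotatory 4π electrocyclisation of the C3=C4–C5=C6 diene, which forms the C3–C6 σ bond and leaves C4=C5 as the cyclobutene double bond; this is the known photochemical valence isomerisation of 2-pyrones to 2-oxabicyclo[2.2.0]hex-5-en-3-ones. The cyclobutene is the one ring that closes, by electrocyclic closure, and the former O1–C2 unit is left as the β-lactone bridge. The two new stereocentres (C1 and C4 of 5) are fixed relative to each other by that bridge, which can span only one face, so ring oxygen and silyloxy group are trans, as are ester and lactone carbonyl; this is the trans arrangement of the spiro oxygens of 22. Nothing in 4 distinguishes the two senses of closure, so 5 should form as the racemate. The step needs chemoselectivity for closure over reversible ring opening to a ketene and over photodimerisation: an aprotic solvent lets the ketene reclose, high dilution disfavours dimerisation, and the Pyrex cut-off keeps light from 5, which should no longer absorb there, so that it can accumulate without losing CO2. Ester and silyl ether are spectators. Because 5 is strained and has captodative bridgeheads it is kept cold and brominated without delay.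

Step 5
Reactants: 5 methyl (1R,4R)-4-[(tert-butyldimethylsilyl)oxy]-3-oxo-2-oxabicyclo[2.2.0]hex-5-ene-1-carboxylate (racemate)
Product: 6 methyl (1R,4R,5R,6R)-5,6-dibromo-4-[(tert-butyldimethylsilyl)oxy]-3-oxo-2-oxabicyclo[2.2.0]hexane-1-carboxylate (racemate)
Conditions: Br2 (1.05 equiv), CH2Cl2, −78 °C, dark
Reagents that add atoms: bromine BrBr
Why: Electrophilic anti addition of Br2 to the only C=C bond through a bromonium ion; the flanking quaternary carbons carry acceptor groups, which disfavours cationic ring contraction. Of the two anti adducts the one with the C5 bromine anti to the bulky bridgehead silyloxy group is expected from either face of bromonium formation, and this places the C6 bromine anti to the lactone oxygen. Saturating the ring before the lactone is opened also removes the conrotatory opening open to a monocyclic 3,4-dioxy cyclobutene.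

Step 6
Reactants: 6 methyl (1R,4R,5R,6R)-5,6-dibromo-4-[(tert-butyldimethylsilyl)oxy]-3-oxo-2-oxabicyclo[2.2.0]hexane-1-carboxylate (racemate)
Product: 8 dimethyl (1R,2R,3R,4R)-3,4-dibromo-1,2-dihydroxycyclobutane-1,2-dicarboxylate (racemate), via hydroxy silyl ether diester 7 (not isolated)
Conditions: HCl (1.25 M in MeOH), 0 to 40 °C
Reagents that add atoms: methanol CO
Why: Acid-catalysed acyl–oxygen methanolysis of the strained β-lactone (alkyl–oxygen cleavage is excluded at the quaternary, acceptor-substituted C1), then acid methanolysis of the tertiary silyl ether in the same medium. No alkoxide is formed, so retro-aldol opening of the cyclobutane is avoided and the four stereocentres are untouched.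

Step 7
Reactants: 9 Meldrum's acid; 10 butanoyl chloride
Product: 11 5-(1-hydroxybutylidene)-2,2-dimethyl-1,3-dioxane-4,6-dione
Conditions: pyridine, CH2Cl2, 0 °C to rt
Reagents that add atoms: none
Why: Standard C-acylation of Meldrum's acid with an acid chloride; the product is the stable enol form.

Step 8
Reactants: 8 dimethyl (1R,2R,3R,4R)-3,4-dibromo-1,2-dihydroxycyclobutane-1,2-dicarboxylate (racemate); 11 5-(1-hydroxybutylidene)-2,2-dimethyl-1,3-dioxane-4,6-dione (two molecules are consumed, one per hydroxyl)
Product: 14 dimethyl (1R,2R,3R,4R)-3,4-dibromo-1,2-bis[(3-oxohexanoyl)oxy]cyclobutane-1,2-dicarboxylate (racemate), via butanoylketene 12 (not isolated), via mono(3-oxohexanoate) 13 (not isolated)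
Conditions: 11 (2.5 equiv in all), toluene, 85 °C
Reagents that add atoms: 5-(1-hydroxybutylidene)-2,2-dimethyl-1,3-dioxane-4,6-dione (the second molecule of 11, which acylates the second hydroxyl) CCCC(O)=C1C(=O)OC(C)(C)OC1=O
Why: Thermolysis of each molecule of the acyl Meldrum's acid releases acetone and CO2 and gives the acylketene, which adds a hindered tertiary alcohol through a six-membered pseudopericyclic transition state under neutral conditions; the first molecule gives monoester 13 and the second acylates the remaining hydroxyl to give 14.

Step 9
Reactants: 14 dimethyl (1R,2R,3R,4R)-3,4-dibromo-1,2-bis[(3-oxohexanoyl)oxy]cyclobutane-1,2-dicarboxylate (racemate)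
Product: 16 (5S,6S,11R,12R)-11,12-dibromo-3,9-dibutanoyl-4,10-dihydroxy-1,7-dioxadispiro[4.0.4.2]dodeca-3,9-diene-2,8-dione (racemate), via half-cyclised keto ester 15 (not isolated)
Conditions: KOtBu (2.4 equiv), THF, −20 to 0 °C; then aq. HCl
Reagents that add atoms: none
Why: Twofold Lacey–Dieckmann cyclisation: each β-keto ester enolate attacks the geminal methyl ester (5-exo-trig) and the acidic 3-acyl tetronic acid consumes the expelled methoxide, which drives the closure. The spiro carbons are not touched; the trans-dibromide has no anti hydrogen for E2 and is a neopentyl-type cyclobutyl halide, so it should be inert to the enolate.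

Step 10
Reactants: 16 (5S,6S,11R,12R)-11,12-dibromo-3,9-dibutanoyl-4,10-dihydroxy-1,7-dioxadispiro[4.0.4.2]dodeca-3,9-diene-2,8-dione (racemate)
Product: 18 (5S,6S,11R,12R)-4,10,11,12-tetrabromo-3,9-dibutanoyl-1,7-dioxadispiro[4.0.4.2]dodeca-3,9-diene-2,8-dione (racemate), via monobromo enol 17 (not isolated)
Conditions: (COBr)2 (3 equiv), DMF (cat.), CH2Cl2, 0 °C to rt
Reagents that add atoms: oxalyl bromide O=C(Br)C(Br)=O
Why: Vilsmeier-type activation of the ring enol followed by addition–elimination of bromide, the known conversion of tetronic acids into 4-bromobutenolides; 2-acyl-1,3-diones react in the same way at the ring oxygen to give ring β-halo enones.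

Step 11
Reactants: 18 (5S,6S,11R,12R)-4,10,11,12-tetrabromo-3,9-dibutanoyl-1,7-dioxadispiro[4.0.4.2]dodeca-3,9-diene-2,8-dione (racemate)
Product: 20 (5S,6S,11R,12R)-4,10,11,12-tetrabromo-3,9-bis[(1R)-1-hydroxybutyl]-1,7-dioxadispiro[4.0.4.2]dodeca-3,9-diene-2,8-dione, via keto alcohol 19 (not isolated)
Conditions: (S)-Me-CBS oxazaborolidine (0.4 equiv), catecholborane (3 equiv), toluene/CH2Cl2, −78 °C; chromatography
Reagents that add atoms: none
Why: Corey–Bakshi–Shibata reduction: the fully substituted alkenyl group is the large and n-propyl the small substituent, so the (S)-catalyst should give the (R)-carbinol at both ketones. Because the reagent sets the carbinols irrespective of the core, the two enantiomers of 18 become diastereomeric diols and their chromatographic separation is the resolution. Twofold reagent control should leave 20 essentially enantiopure.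

Step 12
Reactants: 20 (5S,6S,11R,12R)-4,10,11,12-tetrabromo-3,9-bis[(1R)-1-hydroxybutyl]-1,7-dioxadispiro[4.0.4.2]dodeca-3,9-diene-2,8-dione
Product: 21 (1R)-1-[(5S,6S,11R,12R)-4,10,11,12-tetrabromo-9-[(1R)-1-hydroxybutyl]-2,8-dioxo-1,7-dioxadispiro[4.0.4.2]dodeca-3,9-dien-3-yl]butyl acetate
Conditions: Ac2O (1.0 equiv), pyridine, CH2Cl2, −20 to 0 °C; recovered 20 recycled
Reagents that add atoms: acetic anhydride CC(=O)OC(C)=O
Why: Acylation with one equivalent of anhydride; the two hydroxyls are homotopic, so any monoacylation gives the same compound and only the statistical distribution has to be accepted. DMAP is left out to spare the vinylogous acyl bromides.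

Step 13
Reactants: 21 (1R)-1-[(5S,6S,11R,12R)-4,10,11,12-tetrabromo-9-[(1R)-1-hydroxybutyl]-2,8-dioxo-1,7-dioxadispiro[4.0.4.2]dodeca-3,9-dien-3-yl]butyl acetate
Product: 22 (1S)-1-[(5S,6S,11R,12R)-9-[(1R)-1-acetoxybutyl]-4,10,11,12-tetrabromo-2,8-dioxo-1,7-dioxadispiro[4.0.4.2]dodeca-3,9-dien-3-yl]butyl acetate
Conditions: PPh3, DIAD, AcOH, toluene, −20 °C to rt
Reagents that add atoms: acetic acid CC(O)=O
Why: Mitsunobu reaction: acetate displaces the alkoxyphosphonium group by SN2 and inverts the remaining (R)-carbinol to (S). SN2′ attack is disfavoured because the γ-carbon (C4 of the butenolide) is fully substituted.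

## Compound list

1 | galactaric acid (meso-(2R,3S,4R,5S)-2,3,4,5-tetrahydroxyhexanedioic acid) | [C@@H]([C@@H]([C@H](C(=O)O)O)O)([C@@H](C(=O)O)O)O | starting material
2 | sodium 3-acetoxy-2-oxo-2H-pyran-6-carboxylate | CC(=O)OC1=CC=C(C(=O)[O-])OC1=O.[Na+] | intermediate
3 | methyl 3-hydroxy-2-oxo-2H-pyran-6-carboxylate | COC(=O)C1=CC=C(O)C(=O)O1 | intermediate
4 | methyl 3-[(tert-butyldimethylsilyl)oxy]-2-oxo-2H-pyran-6-carboxylate | COC(=O)C1=CC=C(O[Si](C)(C)C(C)(C)C)C(=O)O1 | intermediate
5 | methyl (1R,4R)-4-[(tert-butyldimethylsilyl)oxy]-3-oxo-2-oxabicyclo[2.2.0]hex-5-ene-1-carboxylate (racemate) | COC(=O)[C@]12OC(=O)[C@@]1(O[Si](C)(C)C(C)(C)C)C=C2 | intermediate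
6 | methyl (1R,4R,5R,6R)-5,6-dibromo-4-[(tert-butyldimethylsilyl)oxy]-3-oxo-2-oxabicyclo[2.2.0]hexane-1-carboxylate (racemate; C5–Br anti to the silyloxy group, C6–Br anti to the lactone oxygen) | COC(=O)[C@]12OC(=O)[C@@]1(O[Si](C)(C)C(C)(C)C)[C@@H](Br)[C@@H]2Br | intermediate
7 | dimethyl (1R,2R,3R,4R)-3,4-dibromo-1-[(tert-butyldimethylsilyl)oxy]-2-hydroxycyclobutane-1,2-dicarboxylate (racemate; not isolated) | COC(=O)[C@@]1(O)[C@@H](Br)[C@H](Br)[C@]1(O[Si](C)(C)C(C)(C)C)C(=O)OC | intermediate
8 | dimethyl (1R,2R,3R,4R)-3,4-dibromo-1,2-dihydroxycyclobutane-1,2-dicarboxylate (racemate) | COC(=O)[C@@]1(O)[C@@H](Br)[C@H](Br)[C@]1(O)C(=O)OC | intermediate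
9 | Meldrum's acid (2,2-dimethyl-1,3-dioxane-4,6-dione) | CC1(C)OC(=O)CC(=O)O1 | starting material
10 | butanoyl chloride | CCCC(Cl)=O | starting material
11 | 5-(1-hydroxybutylidene)-2,2-dimethyl-1,3-dioxane-4,6-dione (butanoyl Meldrum's acid) | CCCC(O)=C1C(=O)OC(C)(C)OC1=O | intermediate
12 | butanoylketene (3-oxohex-1-en-1-one; not isolated) | CCCC(=O)C=C=O | intermediate
13 | dimethyl (1R,2R,3R,4R)-3,4-dibromo-1-hydroxy-2-[(3-oxohexanoyl)oxy]cyclobutane-1,2-dicarboxylate (racemate; not isolated) | CCCC(=O)CC(=O)O[C@]1(C(=O)OC)[C@@H](Br)[C@H](Br)[C@]1(O)C(=O)OC | intermediate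
14 | dimethyl (1R,2R,3R,4R)-3,4-dibromo-1,2-bis[(3-oxohexanoyl)oxy]cyclobutane-1,2-dicarboxylate (racemate) | CCCC(=O)CC(=O)O[C@]1(C(=O)OC)[C@@H](Br)[C@H](Br)[C@]1(OC(=O)CC(=O)CCC)C(=O)OC | intermediate
15 | half-cyclised keto ester: ring A closed as the 3-butanoyl tetronic acid, the other carbinol carbon still bearing CO2Me and the 3-oxohexanoyloxy group (racemate; not isolated) | CCCC(=O)C1=C(O)[C@@]2(OC1=O)[C@@H](Br)[C@H](Br)[C@]2(OC(=O)CC(=O)CCC)C(=O)OC | intermediate
16 | (5S,6S,11R,12R)-11,12-dibromo-3,9-dibutanoyl-4,10-dihydroxy-1,7-dioxadispiro[4.0.4.2]dodeca-3,9-diene-2,8-dione (racemate) | CCCC(=O)C1=C(O)[C@@]2(OC1=O)[C@@H](Br)[C@H](Br)[C@@]21OC(=O)C(C(=O)CCC)=C1O | intermediate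
17 | monobromo enol: as 16 with C4–Br on ring A and C10–OH on ring B (racemate; not isolated) | CCCC(=O)C1=C(Br)[C@@]2(OC1=O)[C@@H](Br)[C@H](Br)[C@@]21OC(=O)C(C(=O)CCC)=C1O | intermediate
18 | (5S,6S,11R,12R)-4,10,11,12-tetrabromo-3,9-dibutanoyl-1,7-dioxadispiro[4.0.4.2]dodeca-3,9-diene-2,8-dione (racemate) | CCCC(=O)C1=C(Br)[C@@]2(OC1=O)[C@@H](Br)[C@H](Br)[C@@]21OC(=O)C(C(=O)CCC)=C1Br | intermediate
19 | keto alcohol: as 18 with one butanoyl group reduced to (1R)-1-hydroxybutyl (not isolated) | CCC[C@@H](O)C1=C(Br)[C@@]2(OC1=O)[C@@H](Br)[C@H](Br)[C@@]21OC(=O)C(C(=O)CCC)=C1Br | intermediate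
20 | (5S,6S,11R,12R)-4,10,11,12-tetrabromo-3,9-bis[(1R)-1-hydroxybutyl]-1,7-dioxadispiro[4.0.4.2]dodeca-3,9-diene-2,8-dione | CCC[C@@H](O)C1=C(Br)[C@@]2(OC1=O)[C@@H](Br)[C@H](Br)[C@@]21OC(=O)C([C@@H](CCC)O)=C1Br | intermediate
21 | (1R)-1-[(5S,6S,11R,12R)-4,10,11,12-tetrabromo-9-[(1R)-1-hydroxybutyl]-2,8-dioxo-1,7-dioxadispiro[4.0.4.2]dodeca-3,9-dien-3-yl]butyl acetate | CCC[C@@H](O)C1=C(Br)[C@@]2(OC1=O)[C@@H](Br)[C@H](Br)[C@@]21OC(=O)C([C@@H](CCC)OC(C)=O)=C1Br | intermediate
22 | (1S)-1-[(5S,6S,11R,12R)-9-[(1R)-1-acetoxybutyl]-4,10,11,12-tetrabromo-2,8-dioxo-1,7-dioxadispiro[4.0.4.2]dodeca-3,9-dien-3-yl]butyl acetate (CNP0266230.1) | CCC[C@H](OC(C)=O)C1=C(Br)[C@@]2(OC1=O)[C@@H](Br)[C@H](Br)[C@@]21OC(=O)C([C@@H](CCC)OC(C)=O)=C1Br | target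

## Step count and risks

Total step count: 13. Longest linear sequence: 12 (steps 1 to 6 and 8 to 13 from galactaric acid; step 7 is a one-step side branch).

**Step 4 (key step).** The excited pyrone may leave mainly by ring opening to the ketene and be diverted there (trapping by traces of nucleophile, loss of the silyl group), or it may dimerise. The 3-silyloxy donor opposite the 6-ester may also move the excitation away from the diene-type state that closes. 5 may revert thermally or lose CO2 on over-irradiation. Fallback: set out from 3 and switch the donor off with an acid-labile acyl-type group. Boc2O/DMAP should give methyl 3-[(tert-butoxycarbonyl)oxy]-2-oxo-2H-pyran-6-carboxylate F1. Irradiation as in step 4 should give the bicyclic carbonate F2, and Br2 at −78 °C the dibromide F3. HCl in MeOH should then open the lactone and remove the carbonate, returning to the route at 8.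

**Step 5.** Regiocontrol in the opening of the bromonium ion may be poor and give the other anti adduct (bromine on C5 syn to the silyl ether). The ester carbonyl may participate across the ring, or the cation may contract the ring. Fallback: set out from 5 and let only the silyl ethers decide. Cold acid-catalysed methanolysis (camphorsulfonic acid, MeOH, −20 °C) should give the hydroxy silyl ether cyclobutene F4. TBSOTf/2,6-lutidine should give the C2-symmetric bis(silyl ether) F5, whose two faces are equivalent and each carry one silyloxy group. Br2 at −78 °C should then give the dibromide F6 with each bromine anti to the neighbouring silyloxy group. HCl in MeOH returns to the route at 8. F4 and F5 must be kept cold because of the ring-opening risk named above.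

**Step 10.** Activation may occur at the exocyclic acyl oxygen and lead to a bromoalkylidene isomer, or stop halfway at the hindered C4 next to the spiro carbon. Fallback: set out from 14 and fix the carbinols before ring closure, so that the tetronic acid has a single enol oxygen. Noyori hydrogenation (RuCl2[(R)-BINAP], H2, MeOH) should give the bis[(3R)-3-hydroxyhexanoate] F7; the two core diastereomers are separated at this stage. TBSOTf/2,6-lutidine should give the bis(silyl ether) F8, and LiN(SiMe3)2 at −78 to −20 °C should close both rings to the bis(3-alkyl tetronic acid) F9. (COBr)2/DMF should give the tetrabromide F10, and HF·pyridine returns to the route at 20.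

**Step 11.** The two diastereomeric diols may differ too little to be separated. Catalyst control may erode on one core. Hydride may add in conjugate fashion with loss of vinylic bromine. Fallback: resolve early and physically. Racemic 8 is separated by preparative chromatography on a chiral stationary phase and the (1R,2R,3R,4R) enantiomer is taken through steps 8 to 11, so that 18 is a single enantiomer and step 11 gives only 20. The fallback sets out from 8 and comes back at 8; it makes no new compound (F0).

**Step 13.** The activated alcohol may eliminate to the 3-(but-1-enyl)butenolide. PPh3 or the hydrazide anion may attack a vinylogous acyl bromide. PPh3 may also debrominate the vicinal dibromide. Fallback: set out from 21 and replace the inversion by oxidation and reduction. Dess–Martin periodinane should give the keto acetate F11. (R)-Me-CBS oxazaborolidine with catecholborane should give the (S)-alcohol F12, and Ac2O/pyridine returns to the route at 22.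

## Further compounds

F1 | step 4 | methyl 3-[(tert-butoxycarbonyl)oxy]-2-oxo-2H-pyran-6-carboxylate | COC(=O)C1=CC=C(OC(=O)OC(C)(C)C)C(=O)O1
F2 | step 4 | methyl (1R,4R)-4-[(tert-butoxycarbonyl)oxy]-3-oxo-2-oxabicyclo[2.2.0]hex-5-ene-1-carboxylate (racemate) | COC(=O)[C@]12OC(=O)[C@@]1(OC(=O)OC(C)(C)C)C=C2
F3 | step 4 | methyl (1R,4R,5R,6R)-5,6-dibromo-4-[(tert-butoxycarbonyl)oxy]-3-oxo-2-oxabicyclo[2.2.0]hexane-1-carboxylate (racemate) | COC(=O)[C@]12OC(=O)[C@@]1(OC(=O)OC(C)(C)C)[C@@H](Br)[C@@H]2Br
F4 | step 5 | dimethyl (1R,2R)-1-[(tert-butyldimethylsilyl)oxy]-2-hydroxycyclobut-3-ene-1,2-dicarboxylate (racemate) | COC(=O)[C@@]1(O)C=C[C@]1(O[Si](C)(C)C(C)(C)C)C(=O)OC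
F5 | step 5 | dimethyl (1R,2R)-1,2-bis[(tert-butyldimethylsilyl)oxy]cyclobut-3-ene-1,2-dicarboxylate (racemate) | COC(=O)[C@@]1(O[Si](C)(C)C(C)(C)C)C=C[C@]1(O[Si](C)(C)C(C)(C)C)C(=O)OC
F6 | step 5 | dimethyl (1R,2R,3R,4R)-3,4-dibromo-1,2-bis[(tert-butyldimethylsilyl)oxy]cyclobutane-1,2-dicarboxylate (racemate) | COC(=O)[C@@]1(O[Si](C)(C)C(C)(C)C)[C@@H](Br)[C@H](Br)[C@]1(O[Si](C)(C)C(C)(C)C)C(=O)OC
F7 | step 10 | dimethyl (1R,2R,3R,4R)-3,4-dibromo-1,2-bis{[(3R)-3-hydroxyhexanoyl]oxy}cyclobutane-1,2-dicarboxylate | CCC[C@@H](O)CC(=O)O[C@]1(C(=O)OC)[C@@H](Br)[C@H](Br)[C@]1(OC(=O)C[C@H](O)CCC)C(=O)OC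
F8 | step 10 | dimethyl (1R,2R,3R,4R)-3,4-dibromo-1,2-bis{[(3R)-3-[(tert-butyldimethylsilyl)oxy]hexanoyl]oxy}cyclobutane-1,2-dicarboxylate | CCC[C@@H](O[Si](C)(C)C(C)(C)C)CC(=O)O[C@]1(C(=O)OC)[C@@H](Br)[C@H](Br)[C@]1(OC(=O)C[C@H](O[Si](C)(C)C(C)(C)C)CCC)C(=O)OC
F9 | step 10 | (5S,6S,11R,12R)-11,12-dibromo-3,9-bis{(1R)-1-[(tert-butyldimethylsilyl)oxy]butyl}-4,10-dihydroxy-1,7-dioxadispiro[4.0.4.2]dodeca-3,9-diene-2,8-dione | CCC[C@@H](O[Si](C)(C)C(C)(C)C)C1=C(O)[C@@]2(OC1=O)[C@@H](Br)[C@H](Br)[C@@]21OC(=O)C([C@@H](CCC)O[Si](C)(C)C(C)(C)C)=C1O
F10 | step 10 | (5S,6S,11R,12R)-4,10,11,12-tetrabromo-3,9-bis{(1R)-1-[(tert-butyldimethylsilyl)oxy]butyl}-1,7-dioxadispiro[4.0.4.2]dodeca-3,9-diene-2,8-dione | CCC[C@@H](O[Si](C)(C)C(C)(C)C)C1=C(Br)[C@@]2(OC1=O)[C@@H](Br)[C@H](Br)[C@@]21OC(=O)C([C@@H](CCC)O[Si](C)(C)C(C)(C)C)=C1Br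
F0 | step 11 | none | none
F11 | step 13 | (1R)-1-[(5S,6S,11R,12R)-4,10,11,12-tetrabromo-9-butanoyl-2,8-dioxo-1,7-dioxadispiro[4.0.4.2]dodeca-3,9-dien-3-yl]butyl acetate | CCCC(=O)C1=C(Br)[C@@]2(OC1=O)[C@@H](Br)[C@H](Br)[C@@]21OC(=O)C([C@@H](CCC)OC(C)=O)=C1Br
F12 | step 13 | (1R)-1-[(5S,6S,11R,12R)-4,10,11,12-tetrabromo-9-[(1S)-1-hydroxybutyl]-2,8-dioxo-1,7-dioxadispiro[4.0.4.2]dodeca-3,9-dien-3-yl]butyl acetate | CCC[C@H](O)C1=C(Br)[C@@]2(OC1=O)[C@@H](Br)[C@H](Br)[C@@]21OC(=O)C([C@@H](CCC)OC(C)=O)=C1Br
A1 | alternative 1 | (1S)-1-(4-bromo-5-cyclopropylidene-2-oxo-2,5-dihydrofuran-3-yl)butyl acetate | CCC[C@H](OC(C)=O)C1=C(Br)C(=C2CC2)OC1=O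
A2 | alternative 1 | oxaspiropentane: epoxide of A1 at the exocyclic double bond, on the face that leads to A3 | CCC[C@H](OC(C)=O)C1=C(Br)[C@]2(OC1=O)OC23CC3
A3 | alternative 1 | (1S)-1-[(4R)-8-bromo-1,6-dioxo-5-oxaspiro[3.4]oct-7-en-7-yl]butyl acetate (spiro butenolide cyclobutanone) | CCC[C@H](OC(C)=O)C1=C(Br)[C@@]2(OC1=O)CCC2=O
A4 | alternative 2 | dimethyl (2R,3R)-tartrate | [C@@H]([C@H](C(=O)OC)O)(C(=O)OC)O
A5 | alternative 2 | dimethyl (1R,2R)-1,2-dihydroxycyclobut-3-ene-1,2-dicarboxylate | COC(=O)[C@@]1(O)C=C[C@]1(O)C(=O)OC
A6 | alternative 2 | dimethyl (1R,2R)-1,2-bis[(3-oxohexanoyl)oxy]cyclobut-3-ene-1,2-dicarboxylate | CCCC(=O)CC(=O)O[C@]1(C(=O)OC)C=C[C@]1(OC(=O)CC(=O)CCC)C(=O)OC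
A7 | alternative 2 | bis-spiro 3-butanoyl tetronic acid cyclobutene (16 with C11=C12 in place of the dibromide) | CCCC(=O)C1=C(O)[C@@]2(OC1=O)C=C[C@@]21OC(=O)C(C(=O)CCC)=C1O
A8 | alternative 3 | cyclobut-3-ene-1,2-dione | O=C1C=CC1=O
A9 | alternative 3 | methyl 3,3-dibromo-2-[(1S)-1-[(tert-butyldimethylsilyl)oxy]butyl]prop-2-enoate | CCC[C@H](O[Si](C)(C)C(C)(C)C)C(C(=O)OC)=C(Br)Br
A10 | alternative 3 | bis-spiro cyclobutene bis(silyl ether) with (S,S) side chains | CCC[C@H](O[Si](C)(C)C(C)(C)C)C1=C(Br)[C@@]2(OC1=O)C=C[C@@]21OC(=O)C([C@H](CCC)O[Si](C)(C)C(C)(C)C)=C1Br
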